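The runs were computed with made-up constants; noise was put on by code.

The easy step is to read the last row of each run, where the readings have levelled off.

| flask | substrate | free catalyst | remark | time |
|---|---|---|---|---|
| theta | 0.66 M | 0.94 mM | run made earlier |  |
| delta | 1 M | 0.94 mM | run made earlier |  |
| zeta | 0.47 M | 0.47 mM | run made earlier |  |
| flask | 0.47 M | 0.94 mM |  | 2.5 h |

- theta (time / h: product / %, substrate / %): 0.200: 20, 84; 0.667: 35, 64; 1.33: 43, 55; 2.00: 42, 55; 2.50: 45, 56
- delta (time / h: product / %, substrate / %): 0.200: 12, 87; 0.667: 31, 69; 1.33: 42, 61; 2.00: 43, 55; 2.50: 46, 59
- zeta (time / h: product / %, substrate / %): 0.200: 12, 90; 0.417: 13, 85; 0.667: 20, 79; 1.33: 25, 75; 2.50: 28, 76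

(scatter of a reading: 1.5 percentage points)

- steps that have been proposed: substrate + free catalyst -> catalyst intermediate; catalyst intermediate -> free catalyst + product; free catalyst -> spent catalyst

- how much product the flask holds at 2.5 h, in percent of the substrate charged
- how much substrate the flask holds at 2.5 h, in percent of the substrate charged

The bench rule says that conversion goes with the catalyst charge. Zeta ends at 28% product on 0.47 mM of free catalyst, so the rule promises 56.0% on 0.94 mM. But theta and delta, charged that way, end at 45% and 46%. A charge ratio of 2.00 bought a product ratio of 1.61.

On the proposed steps, free catalyst either binds substrate or is lost, so each portion of charge takes a share of the substrate remaining, not a set amount. Theta and delta, with different substrate charges, end alike within the scatter, so we carry no substrate term. Our zero of the scale is the even charge, the charge of free catalyst at which a stopped flask holds substrate and product level. Substrate left is then 0.5 raised to the charge over the even charge. Zeta's last row, substrate and the complement of product averaged, reads 1.08 mM, with the scatter of those readings. Zeta stands at 0.435 of it, and the flask at 0.869. So we expect 54.8% substrate and 45.2% product in the flask.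

The forecast says 45% product and 55% substrate, holding that “the final fractional conversion depends on the catalyst charge and not on the substrate charge”.

    substrate + free catalyst → catalyst intermediate (k = 0.939 M⁻¹ s⁻¹)
    catalyst intermediate → free catalyst + product (k = 0.294 s⁻¹)
    free catalyst → spent catalyst (k = 0.00154 s⁻¹)

The flask gives 43.6% product and 56.4% substrate, so the forecast stands. The flask stops short because free catalyst passes into spent catalyst: the same run without that step reaches 99.8% product, against 43.6%. The flask's computed product moves 5 points from that value at a charge of 0.801 mM or 1.09 mM, or at a time of 0.724 h, each moved alone. The neighbour charged with 2.40 mM stands at 2.22 even charges, which gives 21.4% substrate; computed, that neighbour holds 23.1%.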